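**Plan**

- Numbering used below: ring carbons C10 (quaternary, Me and vinyl), C9 (CHOH), C8 (lactone CH–O), C7 (lactone CH), C6 (CH–O-angeloyl), C5 (CH carrying C4(=C15H2)–C3HO); the lactone is C11(=C13H2)–C12.
- Retrosynthesis: C3 is taken back to a methyl group and the O6 ester to the free alcohol; the ring bond C5–C6 is then cut to an aldehyde (C6) tethered to a terminal allene (C5=C4=C15) plus a methyl donor for C4; C7–C8 is cut to an aldehyde plus 3-(bromomethyl)butenolide, and C9–C10 to glyceraldehyde acetonide plus a Z-enynyl bromide.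
- Enabling feature: O6 and the alken-2-yl group on C5 are vicinal and cis on a cyclohexane whose chair is locked by the trans-fused γ-lactone at C7/C8; this is the imprint of a cis-fused five-membered oxanickelacycle Ni–O6–C6–C5–C4.
- Forward order: the chain is joined at C9–C10, then at C7–C8 (which also delivers the α-methylene lactone after an acyl shift from O6 to O8), then the cyclohexane is closed at C5–C6; esterification, allylic C–H oxidation at C3 and desilylation finish the route.
- Stereochemistry: (R)-glyceraldehyde acetonide sets C9 by Felkin addition (its own centre is erased when it is cut down to the C8 aldehyde); the Z-allyl geometry sets C10; Felkin control from C9 and the ring-fixed allyl geometry set C8 and C7; the locked chair and the metallacycle set C5 and C6.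

Key step: step 9

Remark: compounds 1, 3, 10 and 17 are taken to be commercial, and the allylchromium species of steps 2 and 7 are taken to hold their geometry on the time scale of the addition.

**Step 1**
Reactants: 1 (2Z)-3-methylpent-2-en-4-yn-1-ol
Product: 2 (3Z)-5-bromo-3-methylpent-3-en-1-yne
Conditions: PBr3 (0.4 equiv), pyridine (cat.), Et2O, −30 to 0 °C
Reagents that add atoms: phosphorus tribromide, BrP(Br)Br
Why: PBr3 bromination of a primary allylic alcohol (SN2 on the bromophosphite) at low temperature should give the allylic bromide without allylic shift, keeping the Z geometry that later sets the quaternary centre.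

**Step 2**
Reactants: 2 (3Z)-5-bromo-3-methylpent-3-en-1-yne; 3 (4R)-2,2-dimethyl-1,3-dioxolane-4-carbaldehyde
Product: 4 (1S,2S)-1-[(4R)-2,2-dimethyl-1,3-dioxolan-4-yl]-2-ethynyl-2-methylbut-3-en-1-ol
Conditions: CrCl2 (2.5 equiv), LiI (cat.), THF/DMPU, 0 °C to rt
Reagents that add atoms: none
Why: Nozaki–Hiyama–Kishi-type allylation in which the γ,γ-disubstituted allylchromium reagent should keep its Z geometry and add at its substituted terminus through a chair Zimmerman–Traxler transition state (slim ethynyl axial, methyl equatorial), so that the new hydroxyl ends up syn to ethynyl and anti to methyl, while Felkin–Anh attack anti to the ring C–O bond of 3 places it anti to the dioxolane oxygen.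

**Step 3**
Reactants: 4 (1S,2S)-1-[(4R)-2,2-dimethyl-1,3-dioxolan-4-yl]-2-ethynyl-2-methylbut-3-en-1-ol
Product: 5 tert-butyl{[(1S,2S)-1-[(4R)-2,2-dimethyl-1,3-dioxolan-4-yl]-2-ethynyl-2-methylbut-3-en-1-yl]oxy}dimethylsilane
Conditions: TBSOTf, 2,6-lutidine, CH2Cl2, 0 °C to rt
Reagents that add atoms: tert-butyldimethylsilyl trifluoromethanesulfonate, CC(C)(C)[Si](C)(C)OS(=O)(=O)C(F)(F)F
Why: silylation with a silyl triflate and a hindered base protects the congested secondary alcohol, so that this oxygen stays masked through the glycol cleavage and only the later C6 hydroxyl is open to acylation.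

**Step 4**
Reactants: 5 tert-butyl{[(1S,2S)-1-[(4R)-2,2-dimethyl-1,3-dioxolan-4-yl]-2-ethynyl-2-methylbut-3-en-1-yl]oxy}dimethylsilane
Product: 7 tert-butyl{[(1S,2S)-1-[(4R)-2,2-dimethyl-1,3-dioxolan-4-yl]-2-ethenyl-2-methylpenta-3,4-dien-1-yl]oxy}dimethylsilane, via propargylic amine 6 (not isolated)
Conditions: (CH2O)n, Cy2NH, CuI (cat.), 1,4-dioxane, reflux
Reagents that add atoms: formaldehyde (as paraformaldehyde), C=O
Why: Crabbé homologation, in which copper-mediated Mannich coupling of the terminal alkyne with formaldehyde and the secondary amine is followed by intramolecular hydride transfer with loss of the imine, should turn C≡CH into CH=C=CH2 and so install C15; the propargylic position is quaternary, so no alkyne–allene isomerisation competes.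

**Step 5**
Reactants: 7 tert-butyl{[(1S,2S)-1-[(4R)-2,2-dimethyl-1,3-dioxolan-4-yl]-2-ethenyl-2-methylpenta-3,4-dien-1-yl]oxy}dimethylsilane
Product: 9 (2S,3S)-2-[(tert-butyldimethylsilyl)oxy]-3-ethenyl-3-methylhexa-4,5-dienal, via triene diol 8 (not isolated)
Conditions: H5IO6 (1.5 equiv), EtOAc, rt
Reagents that add atoms: none
Why: periodic acid should hydrolyse the terminal acetonide and cleave the resulting 1,2-diol in the same flask (Malaprade glycol cleavage), excising the auxiliary carbon and unveiling the C8 aldehyde; the hindered secondary silyl ether and the alkenes are inert to periodate and the C9 centre is not epimerised under these non-basic conditions.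

**Step 6**
Reactants: 10 3-methylideneoxolan-2-one (α-methylene-γ-butyrolactone)
Product: 12 3-(bromomethyl)furan-2(5H)-one, via dibromolactone 11 (not isolated)
Conditions: Br2, CH2Cl2, 0 °C; then Et3N, 0 °C to rt
Reagents that add atoms: bromine, BrBr
Why: electrophilic addition of bromine to the exocyclic alkene followed by E2 loss of HBr across the ring C3–C4 bond should give the conjugated butenolide that keeps the allylic bromide, the endocyclic alkene being the more stable elimination product.

**Step 7**
Reactants: 9 (2S,3S)-2-[(tert-butyldimethylsilyl)oxy]-3-ethenyl-3-methylhexa-4,5-dienal; 12 3-(bromomethyl)furan-2(5H)-one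
Product: 14 (4S,5R)-5-[(1S,2S)-1-[(tert-butyldimethylsilyl)oxy]-2-ethenyl-2-methylpenta-3,4-dien-1-yl]-4-(hydroxymethyl)-3-methylideneoxolan-2-one, via primary Barbier adduct 13 (not isolated)
Conditions: CrCl2 (3 equiv), THF, 0 °C to rt; then p-TsOH·H2O (cat.), CH2Cl2, rt
Reagents that add atoms: none
Why: chromium Barbier (Nozaki–Hiyama–Kishi-type) allylation in which the ring fixes the allylchromium geometry (ring CH2O trans to CH2Cr), so the chair Zimmerman–Traxler transition state with that group equatorial sets C7 anti to the new C8 hydroxyl, Felkin–Anh attack anti to the C9 silyloxy group sets C8, the allyl transposition creates the exocyclic methylene, and acid-catalysed acyl migration from the primary to the secondary oxygen (translactonisation) should give the more substituted trans-4,5-disubstituted lactone and free the primary alcohol.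

**Step 8**
Reactants: 14 (4S,5R)-5-[(1S,2S)-1-[(tert-butyldimethylsilyl)oxy]-2-ethenyl-2-methylpenta-3,4-dien-1-yl]-4-(hydroxymethyl)-3-methylideneoxolan-2-one
Product: 15 (2R,3R)-2-[(1S,2S)-1-[(tert-butyldimethylsilyl)oxy]-2-ethenyl-2-methylpenta-3,4-dien-1-yl]-4-methylidene-5-oxooxolane-3-carbaldehyde
Conditions: Dess–Martin periodinane, CH2Cl2, 0 °C to rt; filtered through silica and used at once
Reagents that add atoms: none
Why: Dess–Martin oxidation of the primary alcohol under neutral conditions should give the aldehyde without removing the acidic proton at C7 (α to the aldehyde and allylic to the exocyclic alkene), which base would shift into conjugation; no stereocentre is created.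

**Step 9**
Reactants: 15 (2R,3R)-2-[(1S,2S)-1-[(tert-butyldimethylsilyl)oxy]-2-ethenyl-2-methylpenta-3,4-dien-1-yl]-4-methylidene-5-oxooxolane-3-carbaldehyde
Product: 16 (3aS,4S,5S,6S,7S,7aR)-7-[(tert-butyldimethylsilyl)oxy]-6-ethenyl-4-hydroxy-6-methyl-3-methylidene-5-(prop-1-en-2-yl)hexahydro-1-benzofuran-2(3H)-one
Conditions: Ni(cod)2 (10 mol%), Me2Zn (3 equiv), THF, 0 °C; aq. NH4Cl
Reagents that add atoms: dimethylzinc, C[Zn]C
Why: Zerovalent nickel should couple the aldehyde carbon C6 with the proximal π bond of the allene by oxidative cyclisation to a five-membered oxanickelacycle (Ni–O–C6–C5–C4, exocyclic C4=C15H2), after which methyl transfer from zinc to nickel and C–C reductive elimination place the methyl on C4 and release the zinc alkoxide; the closest known reaction type is the nickel-catalysed alkylative cyclisation of allenyl aldehydes with organozincs to cis-2-alkenylcycloalkanols. The cyclohexane closes in a 6-exo-trig mode at the aldehyde carbon, with the reacting allene π bond exocyclic to the new ring, and the metallacycle is only a transient second ring. C6 is controlled by that metallacycle, which must be cis-fused to the forming six-membered ring, so O6 and the alkenyl carbon on C5 end up cis. C5 is controlled by the chair that the trans-fused lactone locks (C7 and C8 substituents diequatorial): the alkenyl branch takes the equatorial site, because the other cis arrangement would put it axial and syn to the axial silyloxy group on C9. The step needs chemoselectivity for the aldehyde/allene pair over the α-methylene lactone and the vinyl group, and regioselectivity for bonding at the substituted allene terminus; the first rests on the fast intramolecular aldehyde–allene coupling at 0 °C and the low reactivity of enoates toward nickel/organozinc conjugate addition, the second on ring size (bonding at the central or distal allene carbon would need a seven- or eight-membered ring).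

**Step 10**
Reactants: 16 (3aS,4S,5S,6S,7S,7aR)-7-[(tert-butyldimethylsilyl)oxy]-6-ethenyl-4-hydroxy-6-methyl-3-methylidene-5-(prop-1-en-2-yl)hexahydro-1-benzofuran-2(3H)-one; 17 (2Z)-2-methylbut-2-enoic acid (angelic acid)
Product: 19 (3aS,4S,5S,6S,7S,7aR)-7-[(tert-butyldimethylsilyl)oxy]-6-ethenyl-6-methyl-3-methylidene-2-oxo-5-(prop-1-en-2-yl)octahydro-1-benzofuran-4-yl (2Z)-2-methylbut-2-enoate, via mixed anhydride 18 (not isolated)
Conditions: 17, 2,4,6-trichlorobenzoyl chloride, Et3N, toluene, rt; then 16, toluene, 80 °C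
Reagents that add atoms: none
Why: Yamaguchi-type esterification in which the mixed anhydride is attacked at the less hindered angeloyl carbonyl by the only free hydroxyl (C6–OH), and the absence of a nucleophilic amine catalyst in hot toluene should keep the Z geometry of the 2-methylbut-2-enoate.

**Step 11**
Reactants: 19 (3aS,4S,5S,6S,7S,7aR)-7-[(tert-butyldimethylsilyl)oxy]-6-ethenyl-6-methyl-3-methylidene-2-oxo-5-(prop-1-en-2-yl)octahydro-1-benzofuran-4-yl (2Z)-2-methylbut-2-enoate
Product: 21 (3aS,4S,5R,6S,7S,7aR)-7-[(tert-butyldimethylsilyl)oxy]-6-ethenyl-6-methyl-3-methylidene-2-oxo-5-(3-oxoprop-1-en-2-yl)octahydro-1-benzofuran-4-yl (2Z)-2-methylbut-2-enoate, via allylic alcohol 20 (not isolated)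
Conditions: SeO2 (2 equiv), 1,4-dioxane, 70 °C
Reagents that add atoms: selenium dioxide, O=[Se]=O
Why: Riley oxidation, in which ene reaction of SeO2 at the electron-rich 1,1-disubstituted alkene, [2,3]-sigmatropic shift and hydrolysis give the primary allylic alcohol that SeO2 oxidises on to the enal; the α-methylene lactone and angelate alkenes are electron-poor, the vinyl group has no allylic hydrogen, and the methyl group should react in preference to the hindered ring methine.

**Step 12**
Reactants: 21 (3aS,4S,5R,6S,7S,7aR)-7-[(tert-butyldimethylsilyl)oxy]-6-ethenyl-6-methyl-3-methylidene-2-oxo-5-(3-oxoprop-1-en-2-yl)octahydro-1-benzofuran-4-yl (2Z)-2-methylbut-2-enoate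
Product: 22 (3aS,4S,5R,6S,7S,7aR)-6-ethenyl-7-hydroxy-6-methyl-3-methylidene-2-oxo-5-(3-oxoprop-1-en-2-yl)octahydro-1-benzofuran-4-yl (2Z)-2-methylbut-2-enoate
Conditions: HF·pyridine, THF/pyridine, 0 °C to rt
Reagents that add atoms: none
Why: fluoride-induced Si–O cleavage under buffered acidic conditions should free the C9 hydroxyl without touching the enal, the α-methylene lactone or the Z-enoate, which are all base-sensitive.

**Compound list**

1 | (2Z)-3-methylpent-2-en-4-yn-1-ol | OC/C=C(/C)C#C | starting material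
2 | (3Z)-5-bromo-3-methylpent-3-en-1-yne | BrC/C=C(/C)C#C | intermediate
3 | (4R)-2,2-dimethyl-1,3-dioxolane-4-carbaldehyde | O=C[C@H]1COC(C)(C)O1 | starting material
4 | (1S,2S)-1-[(4R)-2,2-dimethyl-1,3-dioxolan-4-yl]-2-ethynyl-2-methylbut-3-en-1-ol | C=C[C@@](C)(C#C)[C@H](O)[C@H]1COC(C)(C)O1 | intermediate
5 | tert-butyl{[(1S,2S)-1-[(4R)-2,2-dimethyl-1,3-dioxolan-4-yl]-2-ethynyl-2-methylbut-3-en-1-yl]oxy}dimethylsilane | C=C[C@@](C)(C#C)[C@H](O[Si](C)(C)C(C)(C)C)[C@H]1COC(C)(C)O1 | intermediate
6 | N-cyclohexyl-N-[(4S,5S)-5-[(tert-butyldimethylsilyl)oxy]-5-[(4R)-2,2-dimethyl-1,3-dioxolan-4-yl]-4-ethenyl-4-methylpent-2-yn-1-yl]cyclohexanamine | C=C[C@@](C)(C#CCN(C1CCCCC1)C1CCCCC1)[C@H](O[Si](C)(C)C(C)(C)C)[C@H]1COC(C)(C)O1 | intermediate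
7 | tert-butyl{[(1S,2S)-1-[(4R)-2,2-dimethyl-1,3-dioxolan-4-yl]-2-ethenyl-2-methylpenta-3,4-dien-1-yl]oxy}dimethylsilane | C=C[C@@](C)(C=C=C)[C@H](O[Si](C)(C)C(C)(C)C)[C@H]1COC(C)(C)O1 | intermediate
8 | (2R,3S,4S)-3-[(tert-butyldimethylsilyl)oxy]-4-ethenyl-4-methylhepta-5,6-diene-1,2-diol | C=C[C@@](C)(C=C=C)[C@H](O[Si](C)(C)C(C)(C)C)[C@H](O)CO | intermediate
9 | (2S,3S)-2-[(tert-butyldimethylsilyl)oxy]-3-ethenyl-3-methylhexa-4,5-dienal | C=C[C@@](C)(C=C=C)[C@H](O[Si](C)(C)C(C)(C)C)C=O | intermediate
10 | 3-methylideneoxolan-2-one | C=C1CCOC1=O | starting material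
11 | 3-bromo-3-(bromomethyl)oxolan-2-one | BrCC1(Br)CCOC1=O | intermediate
12 | 3-(bromomethyl)furan-2(5H)-one | BrCC1=CCOC1=O | intermediate
13 | (4S)-4-[(1R,2S,3S)-2-[(tert-butyldimethylsilyl)oxy]-3-ethenyl-1-hydroxy-3-methylhexa-4,5-dien-1-yl]-3-methylideneoxolan-2-one | C=C[C@@](C)(C=C=C)[C@H](O[Si](C)(C)C(C)(C)C)[C@H](O)[C@@H]1COC(=O)C1=C | intermediate
14 | (4S,5R)-5-[(1S,2S)-1-[(tert-butyldimethylsilyl)oxy]-2-ethenyl-2-methylpenta-3,4-dien-1-yl]-4-(hydroxymethyl)-3-methylideneoxolan-2-one | C=C[C@@](C)(C=C=C)[C@H](O[Si](C)(C)C(C)(C)C)[C@@H]1OC(=O)C(=C)[C@H]1CO | intermediate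
15 | (2R,3R)-2-[(1S,2S)-1-[(tert-butyldimethylsilyl)oxy]-2-ethenyl-2-methylpenta-3,4-dien-1-yl]-4-methylidene-5-oxooxolane-3-carbaldehyde | C=C[C@@](C)(C=C=C)[C@H](O[Si](C)(C)C(C)(C)C)[C@@H]1OC(=O)C(=C)[C@H]1C=O | intermediate
16 | (3aS,4S,5S,6S,7S,7aR)-7-[(tert-butyldimethylsilyl)oxy]-6-ethenyl-4-hydroxy-6-methyl-3-methylidene-5-(prop-1-en-2-yl)hexahydro-1-benzofuran-2(3H)-one | C=C[C@]1(C)[C@H](O[Si](C)(C)C(C)(C)C)[C@@H]2OC(=O)C(=C)[C@H]2[C@@H](O)[C@H]1C(C)=C | intermediate
17 | (2Z)-2-methylbut-2-enoic acid (angelic acid) | C/C=C(/C)C(=O)O | starting material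
18 | (2Z)-2-methylbut-2-enoic 2,4,6-trichlorobenzoic anhydride | C/C=C(/C)C(=O)OC(=O)c1c(Cl)cc(Cl)cc1Cl | intermediate
19 | (3aS,4S,5S,6S,7S,7aR)-7-[(tert-butyldimethylsilyl)oxy]-6-ethenyl-6-methyl-3-methylidene-2-oxo-5-(prop-1-en-2-yl)octahydro-1-benzofuran-4-yl (2Z)-2-methylbut-2-enoate | C=C[C@]1(C)[C@H](O[Si](C)(C)C(C)(C)C)[C@@H]2OC(=O)C(=C)[C@H]2[C@@H](OC(=O)/C(C)=C\C)[C@H]1C(C)=C | intermediate
20 | (3aS,4S,5S,6S,7S,7aR)-7-[(tert-butyldimethylsilyl)oxy]-6-ethenyl-5-(3-hydroxyprop-1-en-2-yl)-6-methyl-3-methylidene-2-oxooctahydro-1-benzofuran-4-yl (2Z)-2-methylbut-2-enoate | C=C[C@]1(C)[C@H](O[Si](C)(C)C(C)(C)C)[C@@H]2OC(=O)C(=C)[C@H]2[C@@H](OC(=O)/C(C)=C\C)[C@H]1C(=C)CO | intermediate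
21 | (3aS,4S,5R,6S,7S,7aR)-7-[(tert-butyldimethylsilyl)oxy]-6-ethenyl-6-methyl-3-methylidene-2-oxo-5-(3-oxoprop-1-en-2-yl)octahydro-1-benzofuran-4-yl (2Z)-2-methylbut-2-enoate | C=C[C@]1(C)[C@H](O[Si](C)(C)C(C)(C)C)[C@@H]2OC(=O)C(=C)[C@H]2[C@@H](OC(=O)/C(C)=C\C)[C@H]1C(=C)C=O | intermediate
22 | (3aS,4S,5R,6S,7S,7aR)-6-ethenyl-7-hydroxy-6-methyl-3-methylidene-2-oxo-5-(3-oxoprop-1-en-2-yl)octahydro-1-benzofuran-4-yl (2Z)-2-methylbut-2-enoate | C=C[C@]1(C)[C@H](O)[C@@H]2OC(=O)C(=C)[C@H]2[C@@H](OC(=O)/C(C)=C\C)[C@H]1C(=C)C=O | target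

**Step count and risks**

Total step count: 12. Longest linear sequence: 11 steps (steps 1–5 and 7–12; step 6 prepares a side fragment).

The three steps most likely to fail:

1. Step 9. The nickel catalyst may be drawn to the electron-poor exocyclic alkene of the lactone (conjugate methyl transfer or sequestration), or that alkene may slide into conjugation with the aldehyde before the ring closes. The fallback sets out from 14 and comes back at 16. Diboration of the terminal allene π bond of 14 (B2pin2, Pt(dba)2, PCy3, toluene, 50 °C) should add syn and anti to the quaternary carbon and give the (Z)-2-boryl allylboronate alcohol F1. Dess–Martin oxidation then unmasks the aldehyde bis(boronate) F2, which should close at once, without any metal, by intramolecular allylboration through a chair Zimmerman–Traxler transition state (Z geometry gives the cis product) to the alkenylboronate cyclohexanol F3. Suzuki–Miyaura coupling of F3 with MeI (Pd(dppf)Cl2, K3PO4, THF/H2O) should then give 16.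

2. Step 11. The ene step may attack the ring methine C–H instead of the methyl group, stall at the alcohol, or oxidise the angelate methyl groups. The fallback sets out from 19 and comes back at 21. Ene-type allylic chlorination of the 2-propenyl group (NaOCl, CeCl3·7H2O, CH2Cl2/H2O, 0 °C) should give the 2-(chloromethyl)allyl compound, allylic chloride F4. N-oxide oxidation of the chloride (N-methylmorpholine N-oxide, MeCN, rt; a Kornblum-type oxidation) should then give enal 21.

3. Step 10. Acyl transfer to the hindered axial alcohol may be slow, and the angeloyl unit may drift from Z to E under forcing conditions. The fallback sets out from 16 and comes back at 19. Acylation of 16 with 2-[bis(2,2,2-trifluoroethoxy)phosphoryl]propanoic acid and DCC (CH2Cl2, rt; the small phosphonoketene is the acylating species) should give the phosphonate ester F5. Still–Gennari olefination of F5 with acetaldehyde (KN(SiMe3)2, 18-crown-6, THF, −78 °C) should then build the Z-alkene on the ester already in place and give 19.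

**Further compounds**

F1 | step 9 | alcohol 14 in which the allene has become (Z)-CH=C(Bpin)–CH2Bpin (Bpin on C4 trans to the quaternary carbon) | C=C[C@@](C)(/C=C(/B1OC(C)(C)C(C)(C)O1)CB1OC(C)(C)C(C)(C)O1)[C@H](O[Si](C)(C)C(C)(C)C)[C@@H]1OC(=O)C(=C)[C@H]1CO
F2 | step 9 | the corresponding aldehyde bis(boronate) | C=C[C@@](C)(/C=C(/B1OC(C)(C)C(C)(C)O1)CB1OC(C)(C)C(C)(C)O1)[C@H](O[Si](C)(C)C(C)(C)C)[C@@H]1OC(=O)C(=C)[C@H]1C=O
F3 | step 9 | analogue of 16 carrying a 1-(4,4,5,5-tetramethyl-1,3,2-dioxaborolan-2-yl)ethenyl group on C5 in place of prop-1-en-2-yl | C=C[C@]1(C)[C@H](O[Si](C)(C)C(C)(C)C)[C@@H]2OC(=O)C(=C)[C@H]2[C@@H](O)[C@H]1C(=C)B1OC(C)(C)C(C)(C)O1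
F4 | step 11 | analogue of 19 carrying a 3-chloroprop-1-en-2-yl group on C5 | C=C[C@]1(C)[C@H](O[Si](C)(C)C(C)(C)C)[C@@H]2OC(=O)C(=C)[C@H]2[C@@H](OC(=O)/C(C)=C\C)[C@H]1C(=C)CCl
F5 | step 10 | 2-[bis(2,2,2-trifluoroethoxy)phosphoryl]propanoate ester of 16 at O6 (mixture at the phosphonate α-carbon) | C=C[C@]1(C)[C@H](O[Si](C)(C)C(C)(C)C)[C@@H]2OC(=O)C(=C)[C@H]2[C@@H](OC(=O)C(C)P(=O)(OCC(F)(F)F)OCC(F)(F)F)[C@H]1C(C)=C
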